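**Retrosynthetic overview**

- The strategy rests on the side-chain diene C1′=C2′–C3′=C4′ on chroman C2 (primes count from C2). C1′ carries H and the quaternary chroman C2; C4′ carries CH3 and C5′H2. Closing and reopening the C1′–C4′ bond through a cyclobutene ring exchanges which C4′ substituent is cis to C2′.
- Target ⇐ desilylation ⇐ thermal conrotatory opening of the cis-cyclobutene ⇐ photochemical disrotatory closure of the (1′E,3′E)-diene.
- (1′E,3′E)-Diene ⇐ Mizoroki–Heck coupling of an (R)-2-methyl-2-vinylchroman silyl ether with an (E)-alkenyl iodide (from dihydro-β-ionone via the terminal alkyne and carboalumination–iodination).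
- Vinylchroman ⇐ Pd-catalysed asymmetric allylic O-alkylation (forms O1–C2) of a phenol carrying a (Z)-allyl carbonate, built from 2,5-dihydroxybenzaldehyde by silylation, methylenation and hydroboration/B-alkyl Suzuki coupling.
- Ring order: cyclohexene ring purchased; pyran ring of the chroman (step 7); cyclobutene formed (step 9) and opened again (step 10).

Key step: step 9

Assumption: for the (Z)-carbonate in step 7 the (S,S)-ligand is taken to deliver the (R)-chroman; the sense is to be checked on the first run (correlation with the epoxide route given as fallback), and the (R,R)-ligand is used instead if it is the opposite.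

**Route**

Step 1
Reactants: 1 dihydro-β-ionone [4-(2,6,6-trimethylcyclohex-1-en-1-yl)butan-2-one]
Product: 3 2-(but-3-yn-1-yl)-1,3,3-trimethylcyclohex-1-ene, via enol phosphate 2 (not isolated)
Conditions: LDA (1.1 equiv), THF, −78 °C; ClP(O)(OEt)2, −78 °C → rt; then LDA (2.3 equiv), THF, −78 °C → rt; H2O
Reagents that add atoms: none
Why: kinetic deprotonation on the methyl side, O-phosphorylation and base-induced elimination of diethyl phosphate from the enol phosphate (methyl ketone → terminal alkyne by enol phosphate elimination) should give the alkyne without touching the tetrasubstituted ring alkene.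

Step 2
Reactants: 3 2-(but-3-yn-1-yl)-1,3,3-trimethylcyclohex-1-ene
Product: 5 2-[(3E)-4-iodo-3-methylbut-3-en-1-yl]-1,3,3-trimethylcyclohex-1-ene, via alkenylalane 4 (not isolated)
Conditions: Me3Al (2 equiv), Cp2ZrCl2 (0.25 equiv), CH2Cl2, 0 °C → rt; then I2, THF, −30 → 0 °C
Reagents that add atoms: trimethylaluminium C[Al](C)C; iodine II
Why: Zr-catalysed Negishi carboalumination adds CH3 and Al syn across the terminal alkyne with Al at the terminus, and iodinolysis with retention should give the (E)-iodide in which I is trans to the chain.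

Step 3
Reactants: 6 2,5-dihydroxybenzaldehyde
Product: 7 2-hydroxy-5-[(triisopropylsilyl)oxy]benzaldehyde
Conditions: TIPSCl (1.05 equiv), imidazole, DMF, 0 °C → rt
Reagents that add atoms: triisopropylsilyl chloride CC(C)[Si](Cl)(C(C)C)C(C)C
Why: the 2-OH is hydrogen-bonded to the aldehyde and flanked by it, so silylation should take place selectively at the free 5-OH (chemoselective silyl ether formation).

Step 4
Reactants: 7 2-hydroxy-5-[(triisopropylsilyl)oxy]benzaldehyde
Product: 8 2-ethenyl-4-[(triisopropylsilyl)oxy]phenol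
Conditions: Ph3PCH3Br (2.3 equiv), KOtBu (2.2 equiv), THF, 0 °C → rt
Reagents that add atoms: methyltriphenylphosphonium bromide C[P+](c1ccccc1)(c1ccccc1)c1ccccc1.[Br-]
Why: Wittig methylenation with excess ylide (one equivalent of base is taken up by the phenol) should convert the salicylaldehyde into the o-vinylphenol, which is used without storage.

Step 5
Reactants: 8 2-ethenyl-4-[(triisopropylsilyl)oxy]phenol; 9 (2Z)-3-iodobut-2-en-1-ol
Product: 11 2-[(3Z)-5-hydroxy-3-methylpent-3-en-1-yl]-4-[(triisopropylsilyl)oxy]phenol, via alkylborane 10 (not isolated)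
Conditions: 9-BBN (2.2 equiv), THF, 0 °C → rt; then 9, PdCl2(dppf) (5 mol %), aq K3PO4, DMF, rt
Reagents that add atoms: none
Why: anti-Markovnikov hydroboration of the styrene by 9-BBN followed by B-alkyl Suzuki–Miyaura coupling, which retains the geometry of the alkenyl iodide, should give the geometrically pure (Z)-trisubstituted allylic alcohol.

Step 6
Reactants: 11 2-[(3Z)-5-hydroxy-3-methylpent-3-en-1-yl]-4-[(triisopropylsilyl)oxy]phenol
Product: 12 (2Z)-5-{2-hydroxy-5-[(triisopropylsilyl)oxy]phenyl}-3-methylpent-2-en-1-yl methyl carbonate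
Conditions: ClCO2Me (1.05 equiv), pyridine, CH2Cl2, −20 → 0 °C
Reagents that add atoms: methyl chloroformate COC(=O)Cl
Why: under pyridine the primary allylic alcohol is acylated faster than the un-ionised, ortho-substituted phenol, so the mono-carbonate should form (chemoselective O-acylation).

Step 7
Reactants: 12 (2Z)-5-{2-hydroxy-5-[(triisopropylsilyl)oxy]phenyl}-3-methylpent-2-en-1-yl methyl carbonate
Product: 13 (2R)-2-ethenyl-2-methyl-6-[(triisopropylsilyl)oxy]-3,4-dihydro-2H-chromene
Conditions: Pd2(dba)3·CHCl3 (2 mol %), (S,S)-DACH-phenyl ligand (6 mol %), AcOH (1 equiv), CH2Cl2, rt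
Reagents that add atoms: none
Why: Pd-catalysed asymmetric allylic alkylation (Tsuji–Trost type) ionises the carbonate to a π-allyl complex that the phenol attacks at the more substituted terminus, closing the six-membered pyran ring, and the chiral bisphosphine selects the enantioface of the allyl unit and so sets C2 as (R).

Step 8
Reactants: 13 (2R)-2-ethenyl-2-methyl-6-[(triisopropylsilyl)oxy]-3,4-dihydro-2H-chromene; 5 2-[(3E)-4-iodo-3-methylbut-3-en-1-yl]-1,3,3-trimethylcyclohex-1-ene
Product: 14 (2R)-2-methyl-2-[(1E,3E)-4-methyl-6-(2,6,6-trimethylcyclohex-1-en-1-yl)hexa-1,3-dien-1-yl]-6-[(triisopropylsilyl)oxy]-3,4-dihydro-2H-chromene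
Conditions: Pd(OAc)2 (10 mol %), Ag2CO3 (0.6 equiv), DMF, 50 °C, dark
Reagents that add atoms: none
Why: Mizoroki–Heck alkenylation puts the alkenyl group on the terminal carbon of the vinyl group and syn-β-hydride elimination (no β-hydrogen on quaternary C2) should give the 1′E alkene with the iodide geometry retained as 3′E, C2 being untouched.

Step 9
Reactants: 14 (2R)-2-methyl-2-[(1E,3E)-4-methyl-6-(2,6,6-trimethylcyclohex-1-en-1-yl)hexa-1,3-dien-1-yl]-6-[(triisopropylsilyl)oxy]-3,4-dihydro-2H-chromene
Product: 15 (2R)-2-methyl-2-{(1S,4R)-4-methyl-4-[2-(2,6,6-trimethylcyclohex-1-en-1-yl)ethyl]cyclobut-2-en-1-yl}-6-[(triisopropylsilyl)oxy]-3,4-dihydro-2H-chromene (cis-cyclobutene)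
Conditions: hν 254 nm (low-pressure Hg lamp, quartz), degassed n-pentane (2 mM), 20 °C, to loss of the diene UV band; AgNO3–SiO2 chromatography
Reagents that add atoms: none
Why: Proposed new method: direct π,π* excitation of the s-cis rotamer of the diene at 254 nm (the red edge of the diene band, where s-cis rotamers absorb preferentially, and the trough between the two bands of the aryl silyl ether) should close the C1′–C4′ σ-bond by the photochemically allowed disrotatory 4π-electrocyclisation; the closest known reaction is the closure of simple acyclic alkyl-1,3-dienes such as (E,E)-hexa-2,4-diene to cis-3,4-dimethylcyclobutene on direct irradiation, which has not been used preparatively on a 1,4,4-trisubstituted diene that carries an aryl chromophore. The cyclobutene ring closes in the 4π disrotatory mode, so the two outside groups of the (1′E,3′E)-rotamer, the chroman-2-yl group on C1′ and C5′ on C4′, become cis. The new stereocentres C1′ and C4′ are therefore fixed relative to each other by orbital symmetry together with the diene geometry; their sense relative to C2 is not controlled, so 15 is expected together with its (1R,4S) cis diastereomer, which is not separated from it because both open to the same diene. The step needs closure to compete with E/Z photoisomerisation and with arene excitation: the cyclobutene double bond does not absorb at 254 nm, so the closed material should accumulate as the photochemical sink while the diene isomers keep cycling. Trans-cyclobutenes that arise from photoisomerised diene are tolerated, because step 10 turns them back into 14 for recycling.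

Step 10
Reactants: 15 (2R)-2-methyl-2-{(1S,4R)-4-methyl-4-[2-(2,6,6-trimethylcyclohex-1-en-1-yl)ethyl]cyclobut-2-en-1-yl}-6-[(triisopropylsilyl)oxy]-3,4-dihydro-2H-chromene (cis-cyclobutene, used as obtained in step 9)
Product: 16 (2R)-2-methyl-2-[(1E,3Z)-4-methyl-6-(2,6,6-trimethylcyclohex-1-en-1-yl)hexa-1,3-dien-1-yl]-6-[(triisopropylsilyl)oxy]-3,4-dihydro-2H-chromene
Conditions: toluene (degassed, trace Et3N), 130 °C, sealed tube, dark; AgNO3–SiO2 chromatography
Reagents that add atoms: none
Why: thermal conrotatory 4π-electrocyclic ring opening must turn one of the two cis groups inward, and torquoselectivity sends the bulky tertiary chroman-2-yl group on C1′ outward (1′E), which forces C5′ inward and CH3 outward (3′Z); the cis diastereomer that accompanies 15 differs only in the sense of the ring relative to C2 and opens to the same diene, and the temperature is kept at the lowest value that opens the ring so that the [1,5]-hydrogen shift of the Z-diene stays slow and C2 is not affected.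

Step 11
Reactants: 16 (2R)-2-methyl-2-[(1E,3Z)-4-methyl-6-(2,6,6-trimethylcyclohex-1-en-1-yl)hexa-1,3-dien-1-yl]-6-[(triisopropylsilyl)oxy]-3,4-dihydro-2H-chromene
Product: 17 (2R)-2-methyl-2-[(1E,3Z)-4-methyl-6-(2,6,6-trimethylcyclohex-1-en-1-yl)hexa-1,3-dien-1-yl]-3,4-dihydro-2H-chromen-6-ol (CNP0275099.1)
Conditions: TBAF (1.1 equiv), AcOH (1.1 equiv), THF, 0 °C, Ar
Reagents that add atoms: none
Why: fluoride-induced cleavage of the aryl silyl ether under buffered conditions free of strong acid should free the phenol without isomerising the diene or ionising the allylic C2–O bond.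

**Compound list**

1 | dihydro-β-ionone, 4-(2,6,6-trimethylcyclohex-1-en-1-yl)butan-2-one | CC(=O)CCC1=C(C)CCCC1(C)C | starting material
2 | diethyl 4-(2,6,6-trimethylcyclohex-1-en-1-yl)but-1-en-2-yl phosphate | C=C(CCC1=C(C)CCCC1(C)C)OP(=O)(OCC)OCC | intermediate (not isolated)
3 | 2-(but-3-yn-1-yl)-1,3,3-trimethylcyclohex-1-ene | C#CCCC1=C(C)CCCC1(C)C | intermediate
4 | dimethyl[(1E)-2-methyl-4-(2,6,6-trimethylcyclohex-1-en-1-yl)but-1-en-1-yl]alane | C[Al](C)/C=C(\C)CCC1=C(C)CCCC1(C)C | intermediate (not isolated)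
5 | 2-[(3E)-4-iodo-3-methylbut-3-en-1-yl]-1,3,3-trimethylcyclohex-1-ene | I/C=C(\C)CCC1=C(C)CCCC1(C)C | intermediate
6 | 2,5-dihydroxybenzaldehyde | O=Cc1cc(O)ccc1O | starting material
7 | 2-hydroxy-5-[(triisopropylsilyl)oxy]benzaldehyde | O=Cc1cc(O[Si](C(C)C)(C(C)C)C(C)C)ccc1O | intermediate
8 | 2-ethenyl-4-[(triisopropylsilyl)oxy]phenol | C=Cc1cc(O[Si](C(C)C)(C(C)C)C(C)C)ccc1O | intermediate
9 | (2Z)-3-iodobut-2-en-1-ol | C/C(I)=C/CO | starting material
10 | 2-[2-(9-borabicyclo[3.3.1]nonan-9-yl)ethyl]-4-[(triisopropylsilyl)oxy]phenol | Oc1ccc(O[Si](C(C)C)(C(C)C)C(C)C)cc1CCB1C2CCCC1CCC2 | intermediate (not isolated)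
11 | 2-[(3Z)-5-hydroxy-3-methylpent-3-en-1-yl]-4-[(triisopropylsilyl)oxy]phenol | OC/C=C(/C)CCc1cc(O[Si](C(C)C)(C(C)C)C(C)C)ccc1O | intermediate
12 | (2Z)-5-{2-hydroxy-5-[(triisopropylsilyl)oxy]phenyl}-3-methylpent-2-en-1-yl methyl carbonate | COC(=O)OC/C=C(/C)CCc1cc(O[Si](C(C)C)(C(C)C)C(C)C)ccc1O | intermediate
13 | (2R)-2-ethenyl-2-methyl-6-[(triisopropylsilyl)oxy]-3,4-dihydro-2H-chromene | C=C[C@@]1(C)CCc2cc(O[Si](C(C)C)(C(C)C)C(C)C)ccc2O1 | intermediate
14 | (2R)-2-methyl-2-[(1E,3E)-4-methyl-6-(2,6,6-trimethylcyclohex-1-en-1-yl)hexa-1,3-dien-1-yl]-6-[(triisopropylsilyl)oxy]-3,4-dihydro-2H-chromene | CC1=C(CC/C(C)=C/C=C/[C@@]2(C)CCc3cc(O[Si](C(C)C)(C(C)C)C(C)C)ccc3O2)C(C)(C)CCC1 | intermediate (key-step precursor)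
15 | (2R)-2-methyl-2-{(1S,4R)-4-methyl-4-[2-(2,6,6-trimethylcyclohex-1-en-1-yl)ethyl]cyclobut-2-en-1-yl}-6-[(triisopropylsilyl)oxy]-3,4-dihydro-2H-chromene | CC1=C(CC[C@]3(C)C=C[C@@H]3[C@@]2(C)CCc4cc(O[Si](C(C)C)(C(C)C)C(C)C)ccc4O2)C(C)(C)CCC1 | intermediate (key-step product)
16 | (2R)-2-methyl-2-[(1E,3Z)-4-methyl-6-(2,6,6-trimethylcyclohex-1-en-1-yl)hexa-1,3-dien-1-yl]-6-[(triisopropylsilyl)oxy]-3,4-dihydro-2H-chromene | CC1=C(CC/C(C)=C\C=C\[C@@]2(C)CCc3cc(O[Si](C(C)C)(C(C)C)C(C)C)ccc3O2)C(C)(C)CCC1 | intermediate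
17 | (2R)-2-methyl-2-[(1E,3Z)-4-methyl-6-(2,6,6-trimethylcyclohex-1-en-1-yl)hexa-1,3-dien-1-yl]-3,4-dihydro-2H-chromen-6-ol | CC1=C(CC/C(C)=C\C=C\[C@@]2(C)CCc3cc(O)ccc3O2)C(C)(C)CCC1 | target

**Step count and risks**

Total step count: 11. Longest linear sequence: 9 steps (6 → 17, steps 3–11).

Steps most likely to fail:

1. Step 9 (proposed new method). The excited diene is expected to relax by E/Z isomerisation far more often than it closes, so long irradiation is needed. During that time secondary photochemistry can consume material before cyclobutene accumulates: homolysis of the allylic C2–O bond after arene excitation, or intramolecular [2+2] addition to the ring alkene. The fallback builds the 3′Z geometry by known chemistry; it sets out from 3 and 13 and comes back at 16. Lithiation of 3 (n-BuLi, THF, −78 °C) and trapping with methyl chloroformate gives methyl 5-(2,6,6-trimethylcyclohex-1-en-1-yl)pent-2-ynoate F1. Syn addition of Me2CuLi (THF, −78 °C, quench at −78 °C) gives methyl (2Z)-3-methyl-5-(2,6,6-trimethylcyclohex-1-en-1-yl)pent-2-enoate F2, with the chain cis to the ester. DIBAL-H reduction gives (2Z)-3-methyl-5-(2,6,6-trimethylcyclohex-1-en-1-yl)pent-2-en-1-ol F3. Mitsunobu reaction with 1-phenyl-1H-tetrazole-5-thiol gives 5-{[(2Z)-3-methyl-5-(2,6,6-trimethylcyclohex-1-en-1-yl)pent-2-en-1-yl]sulfanyl}-1-phenyl-1H-tetrazole F4. Oxidation with ammonium molybdate/H2O2 gives 5-{[(2Z)-3-methyl-5-(2,6,6-trimethylcyclohex-1-en-1-yl)pent-2-en-1-yl]sulfonyl}-1-phenyl-1H-tetrazole F5. Lemieux–Johnson cleavage of 13 (cat. OsO4, NaIO4, 2,6-lutidine, dioxane/H2O) gives (2R)-2-methyl-6-[(triisopropylsilyl)oxy]-3,4-dihydro-2H-chromene-2-carbaldehyde F6. Julia–Kocienski olefination of F6 with the anion of F5 (KHMDS, DME, −60 °C) should form C1′=C2′ as the E alkene and keep the 3′Z geometry, giving 16.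

2. Step 8. Carbopalladation of the hindered vinyl group on a quaternary carbon may be slow, and the alkylpalladium intermediate may lose the β-aryloxide and open the pyran ring instead of eliminating hydride. The fallback forms the C2′–C3′ bond by transmetalation instead of insertion; it sets out from 13 and 5 and comes back at 14. Cross-metathesis of 13 with vinylboronic acid pinacol ester (second-generation Ru isopropoxybenzylidene metathesis catalyst, CH2Cl2, 40 °C) gives (2R)-2-methyl-2-[(E)-2-(4,4,5,5-tetramethyl-1,3,2-dioxaborolan-2-yl)ethenyl]-6-[(triisopropylsilyl)oxy]-3,4-dihydro-2H-chromene F7. Suzuki–Miyaura coupling of F7 with 5 (Pd(PPh3)4, aq K3PO4, THF, rt) gives 14 with both alkene geometries retained.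

3. Step 7. Enantioface selection in the cyclisation of the π-allyl complex may be insufficient or of the opposite sense, and attack at the primary allyl terminus may compete. The fallback sets C2 by reagent control with a predictable sense; it sets out from 11 and comes back at 13. Sharpless asymmetric epoxidation of 11 (Ti(OiPr)4, D-(−)-diisopropyl tartrate, t-BuOOH, 4 Å MS, CH2Cl2, −20 °C) gives 2-{2-[(2S,3R)-3-(hydroxymethyl)-2-methyloxiran-2-yl]ethyl}-4-[(triisopropylsilyl)oxy]phenol F8. Opening of the epoxide by the phenol at the tertiary carbon with inversion, closing the six-membered ring (Ti-mediated in the same flask or cat. CSA, CH2Cl2, 0 °C), gives (1R)-1-{(2R)-2-methyl-6-[(triisopropylsilyl)oxy]-3,4-dihydro-2H-chromen-2-yl}ethane-1,2-diol F9. Garegg–Samuelsson olefination of the vicinal diol (PPh3, I2, imidazole, toluene, 90 °C) gives 13.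

Further compounds
F1 | step 9 | methyl 5-(2,6,6-trimethylcyclohex-1-en-1-yl)pent-2-ynoate | COC(=O)C#CCCC1=C(C)CCCC1(C)C
F2 | step 9 | methyl (2Z)-3-methyl-5-(2,6,6-trimethylcyclohex-1-en-1-yl)pent-2-enoate | COC(=O)/C=C(/C)CCC1=C(C)CCCC1(C)C
F3 | step 9 | (2Z)-3-methyl-5-(2,6,6-trimethylcyclohex-1-en-1-yl)pent-2-en-1-ol | OC/C=C(/C)CCC1=C(C)CCCC1(C)C
F4 | step 9 | 5-{[(2Z)-3-methyl-5-(2,6,6-trimethylcyclohex-1-en-1-yl)pent-2-en-1-yl]sulfanyl}-1-phenyl-1H-tetrazole | CC1=C(CC/C(C)=C\CSc2nnnn2-c2ccccc2)C(C)(C)CCC1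
F5 | step 9 | 5-{[(2Z)-3-methyl-5-(2,6,6-trimethylcyclohex-1-en-1-yl)pent-2-en-1-yl]sulfonyl}-1-phenyl-1H-tetrazole | CC1=C(CC/C(C)=C\CS(=O)(=O)c2nnnn2-c2ccccc2)C(C)(C)CCC1
F6 | step 9 | (2R)-2-methyl-6-[(triisopropylsilyl)oxy]-3,4-dihydro-2H-chromene-2-carbaldehyde | O=C[C@@]1(C)CCc2cc(O[Si](C(C)C)(C(C)C)C(C)C)ccc2O1
F7 | step 8 | (2R)-2-methyl-2-[(E)-2-(4,4,5,5-tetramethyl-1,3,2-dioxaborolan-2-yl)ethenyl]-6-[(triisopropylsilyl)oxy]-3,4-dihydro-2H-chromene | CC1(C)OB(/C=C/[C@@]2(C)CCc3cc(O[Si](C(C)C)(C(C)C)C(C)C)ccc3O2)OC1(C)C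
F8 | step 7 | 2-{2-[(2S,3R)-3-(hydroxymethyl)-2-methyloxiran-2-yl]ethyl}-4-[(triisopropylsilyl)oxy]phenol | OC[C@H]1O[C@@]1(C)CCc1cc(O[Si](C(C)C)(C(C)C)C(C)C)ccc1O
F9 | step 7 | (1R)-1-{(2R)-2-methyl-6-[(triisopropylsilyl)oxy]-3,4-dihydro-2H-chromen-2-yl}ethane-1,2-diol | OC[C@@H](O)[C@@]1(C)CCc2cc(O[Si](C(C)C)(C(C)C)C(C)C)ccc2O1
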